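A flask held at 70 °C and one held at 85 °C take the same charge as a flask that changes between them at 2.5 s, so I compare how each divides what became target, isomer of the product A and isomer of the product B.

    starting material ⇌ target (K1 = 2.6, k1 = 0.10 /s, Ea1 = 98.0 kJ/mol, ΔH1 = −10.0 kJ/mol)
    target ⇌ isomer of the product A (K2 = 0.29, k2 = 0.049 /s, Ea2 = 102 kJ/mol, ΔH2 = 28.0 kJ/mol)
    isomer of the product A ⇌ isomer of the product B (K3 = 1.5, k3 = 0.0068 /s, Ea3 = 101 kJ/mol, ΔH3 = −29.0 kJ/mol)
    isomer of the product B ⇌ starting material (k4 = 0.070 /s, Ea4 = 84.0 kJ/mol)
    solid substrate ⇌ starting material, rate k5*(cs5 - [starting material]) while solid is left; crystals form when [starting material] > cs5 (cs5 = 2.0 M, k5 = 2.5 /s)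
    2 starting material → self-condensation product (k6 = 0.0018 /M/s, Ea6 = 77.0 kJ/mol)
    (constants at 70 °C)

all flasks: solid substrate 3.0 M; time 8.0 s
- north-east: temperature 70 °C
- north-west: temperature 85 °C
- south-east: at 70 °C until 2.5 s, from then on at 85 °C

- percent here means solid substrate units held: one self-condensation product counts as two
- a step written with two of one species runs at k times the square of its concentration and takes two of it each time
- solid substrate is a solid; its amount is given per volume of the solution
- the constants hold at 70 °C; other temperatures follow from the activation energies and enthalpies
- at the start none of the solid substrate is in solution
- what has only dissolved of solid substrate counts as not reacted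

1. the flask that comes out highest in share of target in all that became target or isomer of the product A or isomer of the product B, or "all alike" when all lie within 1.5 percentage points (north-east / north-west / south-east / all alike)
2. share of target in all that became target or isomer of the product A or isomer of the product B, north-east
3. share of target in all that became target or isomer of the product A or isomer of the product B, north-west
4. share of target in all that became target or isomer of the product A or isomer of the product B, south-east

My zero is the symmetric case: with isomers of equal standing, target holds a third. The constants tilt that. With target counted as one, isomer of the product A stands at K2 and isomer of the product B at K2 times K3, so target's equilibrium share S, one over the sum of these three standings, is 58.0% at 70 °C.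

Temperature is the first setting. Step 2 speeds up 4.5 times on heating, and every other constant scales by that factor raised to its energy over Ea2. So K2 becomes 0.437 and K3 becomes 0.980. That gives 53.6% at 85 °C, lower than cold. This S at 85 °C is my closing share.

Time is the second setting. Starting material enters target at k1 and isomer of the product B at k4 times K1, K2 and K3, the reverse of step 4, so the entry split E, k1 over the sum of these two constants, is 55.8% cold. Hot, it is 64.6%. In north-east, the forward half-life of target in step 2, 14.1 s, is longer than the 8.0 s allowed, so I keep E there. Hot, that half-life is 3.16 s, shorter than the hot stretch of south-east, so I take the closing share for north-west and south-east.

The solid charge is the last setting. E and S are ratios of first-order constants and contain no concentration, so I expect a small effect.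

I commit to 55.8% for north-east, 53.6% for north-west and 53.6% for south-east. That spread of 2.2 percentage points stands against a margin of 1.5 points, so by hand north-east leads.

The forecast says all alike, with 52%, 53% and 53.5% for north-east, north-west and south-east, “though that call is tight”.

The flasks give 51.7% in north-east, 51.9% in north-west and 51.2% in south-east, so the answer is all alike, and north-east stands 4.1 points under my entry split. Moved alone, the settings shift the north-east answer in this order: time (0.56 points), then solid substrate (0.26 points). South-east stopped at 5.0 s has a hot stretch of 2.50 s, shorter than the hot half-life of target in step 2, so my test does not give it the closing share of 53.6%; it reads 52.3%, with starting material at 28.3% and isomer of the product B at 22.7%. South-east left until 80.0 s reads 53.6%.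

All constants were chosen freely; the run is a simulation.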